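The runs come from a simulation for an exercise, noise included.

At 2.5 min, the time of reading, the flask stands 30.0 s beyond the last reading of the two earlier runs, so I needed a way to carry their curves across that gap.

in all of them: free catalyst 8.5 mM (in portions, 3)
- north-east: starting material 0.034 M; run made earlier; portions every 40 s
- north-west: starting material 0.075 M; run made earlier; portions every 40 s
- flask: starting material 0.050 M; the portions of free catalyst follow each other after 40 s, the first at the start; time 2.5 min

| run | time / s | target / % | starting material / % |
|---|---|---|---|
| north-east | 10.0 | 4 | 89 |
| north-east | 20.0 | 5 | 79 |
| north-east | 30.0 | 7 | 74 |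
| north-east | 60.0 | 10 | 53 |
| north-east | 120 | 19 | 37 |
| north-west | 10.0 | 2 | 89 |
| north-west | 20.0 | 5 | 78 |
| north-west | 30.0 | 7 | 73 |
| north-west | 60.0 | 12 | 57 |
| north-west | 120 | 20 | 36 |

(scatter of a reading: 1.5 percentage points)

* how much target the flask holds at 2.5 min, in percent of the starting material charged
* how much starting material the flask holds at 2.5 min, in percent of the starting material charged



The two runs, at 0.034 M and 0.075 M of starting material, agree in percent within their scatter, so I averaged them for the flask at 0.050 M, which gave run averages of 55.0 % left at 60.0 s and 36.5 % at 120 s. From these I took the late slope, the fall per unit time in the logarithm of the starting material left between those two readings, 0.410 min⁻¹. One extreme flask stops at the last reading and holds 36.5 %, while the other keeps the late slope to the end and holds 29.7 %. I expected the real flask to lie between them, because the slope read over the first 30.0 s of the two runs, 0.616 min⁻¹, is steeper than the late slope although portions were added afterwards, so in those runs the pace fades without having stopped. I committed to the middle, 33.1 %. The selectivity read at the last reading, target per starting material consumed, is 0.307, which, held unchanged on my figure, makes an estimate of 20.5 % target.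

The forecast, made from the same runs on the ground that “the catalyst dies”, said 22 % target and 31 % starting material, so my starting material stood above its figure.

The flask gave 21.1 % target and 33.3 % starting material, which lies between the two extremes.

    2 free catalyst → spent catalyst B (k = 1.30 M⁻¹ s⁻¹)
    starting material ⇌ target (K = 1.40, k = 0.00280 s⁻¹)
    isomer of the product ⇌ starting material (k = 0.00540 s⁻¹)
    target + free catalyst ⇌ isomer of the product + free catalyst, rate k4*[free catalyst]*[target] forward; the back reaction follows from the equilibrium constant (K = 1.20, k = 0.320 M⁻¹ s⁻¹)
    free catalyst → spent catalyst A (k = 0.00450 s⁻¹)
    2 starting material → self-condensation product (k = 3.90 × 10⁻⁵ M⁻¹ s⁻¹)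

The neighbouring flask, with the same charges but read at 1.5 min, falls inside the span of the readings, so I carried the late slope from 60.0 s for 30.0 s and got 44.8 % starting material, and that flask held 44.1 %.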